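## Structural features

The target is a dihydroflavonol 3-methyl ether. Ring A (benzo) is fused through C4a–C8a to the dihydropyranone ring C (O1, C2, C3, C4), and ring B (an aryl group) is attached to C2 by one C–C bond. Ring A carries free hydroxyls at C5 and C6 and a methyl ether at C7; ring B carries 3'-OH and 4'-OMe; C3 bears a methoxy group; C4 is a ketone lying peri to O5. The only stereocentres, C2 (R) and C3 (R), are neighbours and trans, so the ring B aryl group and the C3 methoxy group are both equatorial. C3–H is alpha to the ketone and the O1–C2 bond is beta to it, so base can epimerise C3 or open ring C by E1cB and scramble C2; the 5,6-dihydroxy ring A, with O1 para to the 6-OH, is easily oxidised to a quinone. The difficulty is twofold: two contiguous oxygenated stereocentres next to a carbonyl must be set in the absolute sense, and six oxygens must be told apart, three staying methylated (O3, O7, O4') and three ending free (O5, O6, O3'). The key step exploits the fact that C3 and C4 of ring C are adjacent oxygen-bearing carbons: they are the alkene carbons of a 2-aryl-2H-chromene whose single stereocentre C2 sends both new oxygens to the face away from ring B. The peri relation of C4=O and O5 is the second handle, because it lets one methyl ether on ring A be removed by chelation while the others stay.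

## Logic of the disconnections

**16 from 15.** The bonds cut are the two O–CH2Ph bonds (at O6 and O3') and the O5–CH3 bond. All three hydroxyls that end free are unmasked last, because the free 5,6-dihydroxy ring A is oxidised easily. O6 is deliberately carried as a benzyl ether and not as a methyl ether. A methyl group at O6 would have to be removed beside the 7-OMe group and in the presence of the 4'- and 3-OMe groups, a selectivity that cannot be relied on. With benzyl at O6 the only methyl ether to cleave is the one at O5, which is activated by chelation to C4=O. The gain is that 15 holds every carbon and both stereocentres in protected form. The forward step needs a Lewis acid that removes benzyl and the peri methyl group, spares three other methyl ethers, and involves no base.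

**15 from 14.** The O3–CH3 bond is cut. Adding this methyl group late keeps the C3 oxygen as a free hydroxyl through the oxidation-state change at C4 and exposes the alpha-hydroxy ketone, which is the retron of a diol. The forward step must alkylate a hindered secondary alcohol without forming an enolate, since base would epimerise C3 or open ring C between O1 and C2.

**14 from 13.** This is a change of oxidation level at C4 (C=O back to CH–OH); no skeletal bond is cut. It is made because the C4 carbinol of 13 is benzylic to the electron-rich ring A and can be told apart from the C3 carbinol. The gain is a vicinal diol in which the C4 configuration need not be controlled. The forward step must oxidise one of two secondary alcohols without cleaving the C3–C4 bond.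

**13 from 12.** The C3–O and C4–O bonds are cut together, the reverse of a syn dihydroxylation of C3=C4. The cut is placed here because both carbons carry oxygen in the target and because C2, already present in 12, can control the face of addition, so C3 needs no reagent control. Two stereocentres and two heteroatom bonds are removed and one stereocentre remains. The forward step must deliver both oxygens trans to the ring B aryl group under neutral conditions, as 12 and 13 are acid-labile.

**12 from 9 and 10 (through 11).** The C2–C1' bond between ring C and ring B is cut. This is the one bond whose formation creates the absolute configuration, and cutting it separates a racemic, readily ionised acetal from a commercial aryl nucleophile. The gain is convergence: ring B arrives in one piece with its own protecting group. The forward step must be enantioface-selective at C2 after ionisation of 9 and must attack C2, not C4.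

**9 from 8, and 8 from 7.** The C2–OEt bond is cut, then the oxidation level of C2 is raised from lactol to lactone. The reason is that 7 is stable and easy to make, whereas 8 and 9 are labile and best made just before use. The demand is a reduction that stops at the lactol and an acetalisation mild enough for an electron-rich system.

**7 from 4 and 5 (through 6).** The C3=C4 double bond and the O1–C2 lactone bond are cut. This takes ring C apart into an ortho-hydroxy aldehyde and a two-carbon ylide. The forward step needs the Z geometry for ring closure, which is reached thermally.

**4 from 3.** The bond between ring A and the formyl carbon is cut. Because 3 is symmetrical, with both ortho positions equivalent and the para position occupied, formylation has only one possible outcome. This symmetry is the reason for methyl at both O5 and O7 and benzyl at O6.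

**3 from 1 (through 2).** The aryl C–O bond of the phenol is traced back to the aryl C–CHO bond of 1 by a Baeyer–Villiger transform. 1 is commercial and already has the benzyl group on the central oxygen. The forward step needs aryl migration, which the three alkoxy groups ensure.

## Other disconnections considered

**Alternative 1:** The cut goes through C3–C4 and O1–C2, so ring C is closed by a hetero-[4+2] cycloaddition. Acid removes water from A2 to give the ring A ortho-quinone methide A4, which is trapped by the E enol pivalate A3 to give the flavan-3-yl ester A1.
- In its favour: ring C and both stereocentres arise in one convergent step from two achiral pieces. The E geometry of A3 is carried suprafacially into the 2,3-trans relation. A2 should be reachable in two routine steps from a commercial phenol. On convergence and ring construction this plan is the better one.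
- Against it here:
  - Regiochemistry: the aryl donor and the acyloxy donor of A3 polarise the alkene in opposite senses. Only if the 4-methoxyaryl group dominates does the aryl-bearing carbon end at C2; the reverse orientation would put the aryl group on C3.
  - Absolute configuration must come from an external chiral acid, and enol esters are a less proven class of 2π partner for A4-type heterodienes.
  - A1 arrives with C4 as CH2. A benzylic oxidation next to an acyloxy-bearing carbon, removal of a hindered pivalate from an alpha-acyloxy ketone (basic or reductive, both threatening C3 or C4=O), and O-methylation still lie ahead.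
- Comparison: both plans have a pericyclic key step. The chosen one asks only for facial selectivity, which the substrate supplies; this one asks for regio-, endo/exo- and enantiocontrol at once. In step count the two should be about equal, the saving at the front being spent on redox and protecting-group corrections at C3 and C4.

**Alternative 2:** The cut is C2–C3. A chiral dirhodium tetracarboxylate such as Rh2(PTTL)4 (divalent rhodium; the enantiomer that gives the required C2 configuration) would decompose the diazomethyl ketone A6. The carbene at C3 would insert into one of the two enantiotopic benzylic C–H bonds of the O–CH2–aryl group, closing ring C to give the flavanone A5.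
- In its favour: A6 should be assembled in few steps by O-alkylation and diazo transfer. The C–H bond is ideally activated (benzylic, alpha to oxygen, para-methoxy donor). C4 is delivered at the ketone oxidation level, which is better than the chosen plan, where C4 is oxidised after the key step. The front end is also shorter.
- Against it here:
  - Acceptor-only carbenes from diazomethyl ketones are the class least well controlled by chiral dirhodium catalysts.
  - The ether oxygen sits five atoms from the carbene, so attack of that oxygen on the carbene followed by a Stevens [1,2]-shift of the electron-rich benzyl group competes with the six-membered insertion, as does cyclopropanation of ring B.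
  - A5 still lacks the C3 oxygen. It must be introduced through an enol derivative of A5, exactly the situation in which ring C opens by beta-elimination of the phenoxide and C2 is scrambled, and then methylated.
- Comparison: on redox economy and on the number of steps to the ring C ketone this plan is equal or better. On security of the stereocentres it is weaker: the chosen plan sets C2 by an established catalytic arylation and never enolises the ketone under base, whereas here C2 rests on a less certain insertion and must survive an enolisation.

**Alternative 3:** The cuts are O1–C8a and C4–C4a, so ring A is added last as an aryne. CsF would release the aryne A10 from the silyl triflate A9. The alkoxide of the anti hydroxy ester A8 adds at the aryne carbon remote from the flanking methoxy group, and the resulting aryl anion, next to that methoxy group, attacks the ester to close ring C and give A7.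
- In its favour: this is the most convergent of the four plans. Both stereocentres and the C3 methyl ether come in from an acyclic ester that asymmetric aldol chemistry can supply. The inductive effect of the flanking methoxy group directs the addition to A10 in the sense required. C4 appears directly as the ketone, and only a deprotection follows. On step economy after the key step and on convergence it is better than the chosen plan.
- Against it here:
  - A8 is an aldol, and its alkoxide can revert by retro-aldol under the basic fluoride conditions. It can also be simply O-arylated if the aryl anion is protonated by a second molecule of A8 before it acylates.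
  - A8 must be the anti isomer, which a syn dihydroxylation of the corresponding E alkene does not give. An anti-selective glycolate aldol is needed.
  - A9 should cost three to four steps.
  - A7 sits throughout in a basic medium in which C3 can epimerise and ring C can open.
  - With three methyl ethers on ring A, A7 meets the same end-game problem at O6 as discussed for 16 from 15, so O6 would have to be benzylated here too.
- Comparison: structurally the plans differ in where the stereocentres come from (acyclic, catalyst-controlled aldol here; ring-bound substrate control in the chosen plan). Mechanistically this plan rests on an anionic cascade with several exits, the chosen one on a concerted addition with one. This plan should be shorter by two or three steps if the annulation works, so it is better on economy and weaker on predictability.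

Key step: step 7

Assumption: the tartaric acid monoamide of step 6 is written in its (2S,3S) form; if that enantiomer delivers the aryl group to the wrong face, its (2R,3R) antipode, equally available, is used to obtain 2S.

## Route

Step 1
Reactants: 1 4-(benzyloxy)-3,5-dimethoxybenzaldehyde
Product: 3 4-(benzyloxy)-3,5-dimethoxyphenol, via aryl formate 2 (not isolated)
Conditions: mCPBA, CH2Cl2, 0 °C to rt; then K2CO3 (cat.), MeOH, rt
Reagents that add atoms: mCPBA (3-chloroperoxybenzoic acid), OOC(=O)c1cccc(Cl)c1
Why: Baeyer–Villiger oxidation of an electron-rich benzaldehyde (Dakin type): the aryl group migrates in the Criegee adduct to give formate 2, which is methanolysed to the phenol. The symmetry of 3 leaves only one kind of ortho carbon for the next step.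

Step 2
Reactants: 3 4-(benzyloxy)-3,5-dimethoxyphenol
Product: 4 3-(benzyloxy)-6-hydroxy-2,4-dimethoxybenzaldehyde
Conditions: MgCl2, Et3N, (CH2O)n, MeCN, reflux; then aq. HCl
Reagents that add atoms: paraformaldehyde (as formaldehyde), C=O
Why: Casnati–Skattebøl ortho-formylation: the magnesium phenoxide delivers formaldehyde to the ortho carbon and the benzylic alkoxide formed is oxidised by a second formaldehyde through hydride transfer. The two ortho positions are equivalent and the para position is blocked, so a single aldehyde is expected.

Step 3
Reactants: 4 3-(benzyloxy)-6-hydroxy-2,4-dimethoxybenzaldehyde; 5 ethyl (triphenylphosphoranylidene)acetate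
Product: 7 6-(benzyloxy)-5,7-dimethoxy-2H-chromen-2-one, via ethyl E-hydroxycinnamate 6 (not isolated)
Conditions: PhNEt2, reflux
Reagents that add atoms: none
Why: Wittig olefination with a stabilised ylide gives cinnamate 6; at the reflux temperature of N,N-diethylaniline the E ester isomerises and lactonises with loss of ethanol, the standard passage from salicylaldehydes to coumarins.

Step 4
Reactants: 7 6-(benzyloxy)-5,7-dimethoxy-2H-chromen-2-one
Product: 8 6-(benzyloxy)-5,7-dimethoxy-2H-chromen-2-ol (racemic lactol)
Conditions: i-Bu2AlH (1.1 equiv), CH2Cl2, −78 °C; then aq. KNaC4H4O6
Reagents that add atoms: none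
Why: Partial reduction of a lactone by DIBAL-H: the tetrahedral aluminium alkoxide is stable at −78 °C and collapses only on work-up, so reduction should stop at the lactol; the ethers are inert.

Step 5
Reactants: 8 6-(benzyloxy)-5,7-dimethoxy-2H-chromen-2-ol
Product: 9 6-(benzyloxy)-2-ethoxy-5,7-dimethoxy-2H-chromene (racemic)
Conditions: EtOH, pyridinium 4-toluenesulfonate (cat.), 4 Å MS, rt; then Et3N
Reagents that add atoms: ethanol, CCO
Why: Acid-catalysed acetalisation: the lactol ionises at C2 to a benzopyrylium ion that ethanol captures. A weak acid and a basic quench are chosen because the 5,7-dioxygenated acetal is labile.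

Step 6
Reactants: 9 6-(benzyloxy)-2-ethoxy-5,7-dimethoxy-2H-chromene; 10 [3-(benzyloxy)-4-methoxyphenyl]boronic acid
Product: 12 (2S)-6-(benzyloxy)-2-[3-(benzyloxy)-4-methoxyphenyl]-5,7-dimethoxy-2H-chromene, via diethyl arylboronate 11 (not isolated)
Conditions: 10, EtOH, toluene, azeotropic drying; then 9, (2S,3S)-4-(dibenzylamino)-2,3-dihydroxy-4-oxobutanoic acid (10 mol%), Yb(OTf)3 (5 mol%), EtOAc, −20 to 4 °C
Reagents that add atoms: none
Why: Enantioselective addition of a boronate to a chromene acetal under combined chiral Brønsted acid and Lewis acid catalysis: Yb(OTf)3 ionises 9 to the planar benzopyrylium ion, the tartaric acid monoamide exchanges onto the boron of 11, and the chiral boronate delivers the aryl group to one face of C2, which sets C2 as S. The peri 5-OMe group disfavours attack at C4, and the non-oxidising trivalent ytterbium salt suits the electron-rich substrate.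

Step 7
Reactants: 12 (2S)-6-(benzyloxy)-2-[3-(benzyloxy)-4-methoxyphenyl]-5,7-dimethoxy-2H-chromene
Product: 13 (2R,3S,4S)-6-(benzyloxy)-2-[3-(benzyloxy)-4-methoxyphenyl]-5,7-dimethoxy-3,4-dihydro-2H-chromene-3,4-diol
Conditions: OsO4 (3 mol%), NMO (1.5 equiv), acetone/H2O, 0 °C to rt, dark; then aq. Na2SO3
Reagents that add atoms: osmium tetroxide, O=[Os](=O)(=O)=O; N-methylmorpholine N-oxide, C[N+]1([O-])CCOCC1; water, O
Why: OsO4 (octavalent osmium) adds across C3=C4 in a concerted, suprafacial [3+2] cycloaddition to give a cyclic osmate ester of hexavalent osmium, which water hydrolyses to the cis diol while NMO returns osmium to the octavalent state (Upjohn dihydroxylation). The closest known reaction type is the catalytic dihydroxylation of cis-disubstituted styrenes, in particular of flav-3-enes, which give 2,3-trans-3,4-cis flavan-3,4-diols. No ring is closed; the C3–O and C4–O bonds are the only bonds formed. C3 and C4 are cis to each other because both oxygens come from one osmium centre, and both are trans to the aryl group because the C2 substituent covers its own face of the ring C half-chair, so C2 is the controlling element for both new centres (3S, 4S). The selectivity needed is facial only: there is one alkene, both its carbons are oxidised, and the electron-rich arenes and benzyl ethers are inert to OsO4. C2 keeps its geometry but its descriptor changes from S to R, because C3 now outranks the aryl carbon. Neutral conditions in the dark are used because 12 can ring-open photochemically and 13 ionises readily at C4; the C4 configuration is erased in step 8, so only C3 matters for the target.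

Step 8
Reactants: 13 (2R,3S,4S)-6-(benzyloxy)-2-[3-(benzyloxy)-4-methoxyphenyl]-5,7-dimethoxy-3,4-dihydro-2H-chromene-3,4-diol
Product: 14 (2R,3R)-6-(benzyloxy)-2-[3-(benzyloxy)-4-methoxyphenyl]-3-hydroxy-5,7-dimethoxy-2,3-dihydro-4H-chromen-4-one
Conditions: activated MnO2 (excess), CH2Cl2, rt
Reagents that add atoms: none
Why: Chemoselective oxidation of a benzylic alcohol by activated MnO2: the C4 carbinol is activated by the electron-rich ring A, whereas the C3 carbinol is an ordinary secondary alcohol. C3 keeps its geometry (its descriptor becomes R because C4=O now outranks C2), and the neutral medium avoids enolisation.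

Step 9
Reactants: 14 (2R,3R)-6-(benzyloxy)-2-[3-(benzyloxy)-4-methoxyphenyl]-3-hydroxy-5,7-dimethoxy-2,3-dihydro-4H-chromen-4-one
Product: 15 (2R,3R)-6-(benzyloxy)-2-[3-(benzyloxy)-4-methoxyphenyl]-3,5,7-trimethoxy-2,3-dihydro-4H-chromen-4-one
Conditions: Me3OBF4, 1,8-bis(dimethylamino)naphthalene, 4 Å MS, CH2Cl2, 0 °C to rt
Reagents that add atoms: trimethyloxonium tetrafluoroborate, C[O+](C)C.F[B-](F)(F)F
Why: O-Methylation with Meerwein's salt buffered by a hindered, non-nucleophilic amine: the oxonium salt alkylates the neutral hydroxyl and the amine only takes up the proton afterwards. No enolate forms, so neither C3 epimerisation nor E1cB opening of ring C is expected.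

Step 10
Reactants: 15 (2R,3R)-6-(benzyloxy)-2-[3-(benzyloxy)-4-methoxyphenyl]-3,5,7-trimethoxy-2,3-dihydro-4H-chromen-4-one
Product: 16 (2R,3R)-5,6-dihydroxy-2-(3-hydroxy-4-methoxyphenyl)-3,7-dimethoxy-2,3-dihydro-4H-chromen-4-one
Conditions: BCl3, C6HMe5, CH2Cl2, −78 to 0 °C; then MeOH/H2O
Reagents that add atoms: none
Why: Lewis acid dealkylation: BCl3 cleaves the two benzyl ethers at low temperature (the benzyl cation is captured by pentamethylbenzene in a Friedel–Crafts reaction) and, through the chelate between C4=O and O5, removes the peri 5-O-methyl group selectively. The 7-, 4'- and 3-methyl ethers lack this activation and should remain, and no base touches C2 or C3.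

## Compound list

1 | 4-(benzyloxy)-3,5-dimethoxybenzaldehyde | COc1cc(C=O)cc(OC)c1OCc1ccccc1 | starting material
2 | 4-(benzyloxy)-3,5-dimethoxyphenyl formate | COc1cc(OC=O)cc(OC)c1OCc1ccccc1 | intermediate
3 | 4-(benzyloxy)-3,5-dimethoxyphenol | COc1cc(O)cc(OC)c1OCc1ccccc1 | intermediate
4 | 3-(benzyloxy)-6-hydroxy-2,4-dimethoxybenzaldehyde | COc1cc(O)c(C=O)c(OC)c1OCc1ccccc1 | intermediate
5 | ethyl (triphenylphosphoranylidene)acetate | CCOC(=O)C=P(c1ccccc1)(c1ccccc1)c1ccccc1 | starting material
6 | ethyl (2E)-3-[3-(benzyloxy)-6-hydroxy-2,4-dimethoxyphenyl]prop-2-enoate | CCOC(=O)/C=C/c1c(O)cc(OC)c(OCc2ccccc2)c1OC | intermediate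
7 | 6-(benzyloxy)-5,7-dimethoxy-2H-chromen-2-one | O=c1ccc2c(OC)c(OCc3ccccc3)c(OC)cc2o1 | intermediate
8 | 6-(benzyloxy)-5,7-dimethoxy-2H-chromen-2-ol (racemic) | OC1C=Cc2c(OC)c(OCc3ccccc3)c(OC)cc2O1 | intermediate
9 | 6-(benzyloxy)-2-ethoxy-5,7-dimethoxy-2H-chromene (racemic) | CCOC1C=Cc2c(OC)c(OCc3ccccc3)c(OC)cc2O1 | intermediate
10 | [3-(benzyloxy)-4-methoxyphenyl]boronic acid | COc1ccc(B(O)O)cc1OCc1ccccc1 | starting material
11 | diethyl [3-(benzyloxy)-4-methoxyphenyl]boronate | CCOB(OCC)c1ccc(OC)c(OCc2ccccc2)c1 | intermediate
12 | (2S)-6-(benzyloxy)-2-[3-(benzyloxy)-4-methoxyphenyl]-5,7-dimethoxy-2H-chromene | COc1ccc([C@H]2Oc3cc(OC)c(OCc4ccccc4)c(OC)c3C=C2)cc1OCc1ccccc1 | intermediate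
13 | (2R,3S,4S)-6-(benzyloxy)-2-[3-(benzyloxy)-4-methoxyphenyl]-5,7-dimethoxy-3,4-dihydro-2H-chromene-3,4-diol | COc1ccc([C@H]2Oc3cc(OC)c(OCc4ccccc4)c(OC)c3[C@H](O)[C@@H]2O)cc1OCc1ccccc1 | intermediate
14 | (2R,3R)-6-(benzyloxy)-2-[3-(benzyloxy)-4-methoxyphenyl]-3-hydroxy-5,7-dimethoxy-2,3-dihydro-4H-chromen-4-one | COc1ccc([C@H]2Oc3cc(OC)c(OCc4ccccc4)c(OC)c3C(=O)[C@@H]2O)cc1OCc1ccccc1 | intermediate
15 | (2R,3R)-6-(benzyloxy)-2-[3-(benzyloxy)-4-methoxyphenyl]-3,5,7-trimethoxy-2,3-dihydro-4H-chromen-4-one | COc1ccc([C@H]2Oc3cc(OC)c(OCc4ccccc4)c(OC)c3C(=O)[C@@H]2OC)cc1OCc1ccccc1 | intermediate
16 | (2R,3R)-5,6-dihydroxy-2-(3-hydroxy-4-methoxyphenyl)-3,7-dimethoxy-2,3-dihydro-4H-chromen-4-one | COc1ccc([C@H]2Oc3cc(OC)c(O)c(O)c3C(=O)[C@@H]2OC)cc1O | target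

## Step count and least certain steps

Total step count: 10. Longest linear sequence: 10 steps (1 to 16); 5 and 10 are commercial and enter at steps 3 and 6.

**Step 7 (key step).**
- What may go wrong: incomplete facial discrimination if the aryl group does not shield its face effectively; slow turnover at a cis-disubstituted alkene flanked by the peri 5-OMe group; ionisation of the product at C4 during a long reaction.
- Fallback: setting out from 12, epoxidation with dimethyldioxirane in acetone at low temperature should again occur anti to the aryl group and give (2R,3S,4S)-6-(benzyloxy)-2-[3-(benzyloxy)-4-methoxyphenyl]-3,4-epoxy-5,7-dimethoxychromane F1. Buffered aqueous opening at the benzylic C4 with inversion would give the 3,4-trans diol (2R,3S,4R)-6-(benzyloxy)-2-[3-(benzyloxy)-4-methoxyphenyl]-5,7-dimethoxy-3,4-dihydro-2H-chromene-3,4-diol F2. Because C4 becomes a carbonyl carbon, F2 (or any mixture of F2 with 13) is oxidised with MnO2 as in step 8 and the route is rejoined at 14. C3 is still set trans to the aryl group by C2.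

**Step 6.**
- What may go wrong: erosion of enantioselectivity by uncatalysed addition to a long-lived, strongly stabilised benzopyrylium ion; competing attack at C4; protodeboronation of the electron-rich boronate.
- Fallback: setting out from 9 and 10, a base-free cross-coupling with Ni(cod)2 (zerovalent nickel) and PPh3 works by a different mechanism (oxidative addition into the allylic acetal C–O bond, transmetalation, reductive elimination). It should give racemic 6-(benzyloxy)-2-[3-(benzyloxy)-4-methoxyphenyl]-5,7-dimethoxy-2H-chromene F3. F3 is resolved by preparative chromatography on a chiral stationary phase to return to 12. A chiral phosphonite in place of PPh3 could later make this coupling enantioselective.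

**Step 8.**
- What may go wrong: oxidative cleavage of the C3–C4 glycol bond by MnO2; sluggish oxidation, because in the cis diol the C4 hydroxyl is pseudo-axial (away from the peri 5-OMe group) and the C4–H bond then lies near the plane of ring A, with poor benzylic overlap.
- Fallback: setting out from 13, heating with Bu2SnO in toluene with removal of water should give the stannylene acetal (2R,3R,4S)-6-(benzyloxy)-2-[3-(benzyloxy)-4-methoxyphenyl]-5,7-dimethoxychromane-3,4-diyl dibutylstannylene acetal F4. Brominolysis of F4 with N-bromosuccinimide in CH2Cl2 oxidises one carbinol of a cis diol to the ketone, by precedent the axial one, which here is also the benzylic C4. The route is rejoined at 14.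

**Step 10.**
- What may go wrong: loss of further methyl groups (7-OMe or 4'-OMe, each next to a newly formed boron aryloxide, or the 3-OMe chelated to C4=O) if the temperature or time is excessive; Friedel–Crafts benzylation of the electron-rich product; air oxidation of ring A during work-up.
- Fallback: setting out from 15, MgI2·OEt2 in THF/toluene removes only the peri methyl group through a magnesium chelate and should give (2R,3R)-6-(benzyloxy)-2-[3-(benzyloxy)-4-methoxyphenyl]-5-hydroxy-3,7-dimethoxy-2,3-dihydro-4H-chromen-4-one F5. Hydrogenolysis of F5 (H2, 10% Pd/C, EtOAc, rt) then removes both benzyl ethers under neutral conditions and arrives at 16.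

## Further compounds

F1 | step 7 | (2R,3S,4S)-6-(benzyloxy)-2-[3-(benzyloxy)-4-methoxyphenyl]-3,4-epoxy-5,7-dimethoxychromane | COc1ccc([C@H]2Oc3cc(OC)c(OCc4ccccc4)c(OC)c3[C@@H]4O[C@@H]42)cc1OCc1ccccc1
F2 | step 7 | (2R,3S,4R)-6-(benzyloxy)-2-[3-(benzyloxy)-4-methoxyphenyl]-5,7-dimethoxy-3,4-dihydro-2H-chromene-3,4-diol | COc1ccc([C@H]2Oc3cc(OC)c(OCc4ccccc4)c(OC)c3[C@@H](O)[C@@H]2O)cc1OCc1ccccc1
F3 | step 6 | racemic 6-(benzyloxy)-2-[3-(benzyloxy)-4-methoxyphenyl]-5,7-dimethoxy-2H-chromene | COc1ccc(C2Oc3cc(OC)c(OCc4ccccc4)c(OC)c3C=C2)cc1OCc1ccccc1
F4 | step 8 | (2R,3R,4S)-6-(benzyloxy)-2-[3-(benzyloxy)-4-methoxyphenyl]-5,7-dimethoxychromane-3,4-diyl dibutylstannylene acetal | COc1ccc([C@H]2Oc3cc(OC)c(OCc4ccccc4)c(OC)c3[C@@H]5O[Sn](CCCC)(CCCC)O[C@@H]52)cc1OCc1ccccc1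
F5 | step 10 | (2R,3R)-6-(benzyloxy)-2-[3-(benzyloxy)-4-methoxyphenyl]-5-hydroxy-3,7-dimethoxy-2,3-dihydro-4H-chromen-4-one | COc1ccc([C@H]2Oc3cc(OC)c(OCc4ccccc4)c(O)c3C(=O)[C@@H]2OC)cc1OCc1ccccc1
A1 | alternative 1 | (2R,3S)-2-[3-(benzyloxy)-4-methoxyphenyl]-5,6,7-trimethoxychroman-3-yl pivalate | COc1ccc([C@H]2Oc3cc(OC)c(OC)c(OC)c3C[C@@H]2OC(=O)C(C)(C)C)cc1OCc1ccccc1
A2 | alternative 1 | 2-(hydroxymethyl)-3,4,5-trimethoxyphenol | COc1cc(O)c(CO)c(OC)c1OC
A3 | alternative 1 | (E)-2-[3-(benzyloxy)-4-methoxyphenyl]ethenyl 2,2-dimethylpropanoate | COc1ccc(/C=C/OC(=O)C(C)(C)C)cc1OCc1ccccc1
A4 | alternative 1 | 3,4,5-trimethoxy-6-methylidenecyclohexa-2,4-dien-1-one | C=C1C(=O)C=C(OC)C(OC)=C1OC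
A5 | alternative 2 | (2S)-2-[3-(benzyloxy)-4-methoxyphenyl]-5,6,7-trimethoxychroman-4-one | COc1ccc([C@H]2Oc3cc(OC)c(OC)c(OC)c3C(=O)C2)cc1OCc1ccccc1
A6 | alternative 2 | 1-[2-{[3-(benzyloxy)-4-methoxyphenyl]methoxy}-4,5,6-trimethoxyphenyl]-2-diazoethan-1-one | COc1ccc(COc2cc(OC)c(OC)c(OC)c2C(=O)C=[N+]=[N-])cc1OCc1ccccc1
A7 | alternative 3 | (2R,3R)-2-[3-(benzyloxy)-4-methoxyphenyl]-3,5,6,7-tetramethoxychroman-4-one | COc1ccc([C@H]2Oc3cc(OC)c(OC)c(OC)c3C(=O)[C@@H]2OC)cc1OCc1ccccc1
A8 | alternative 3 | methyl (2R,3R)-3-[3-(benzyloxy)-4-methoxyphenyl]-3-hydroxy-2-methoxypropanoate | COc1ccc([C@@H](O)[C@@H](OC)C(=O)OC)cc1OCc1ccccc1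
A9 | alternative 3 | 3,4,5-trimethoxy-2-(trimethylsilyl)phenyl trifluoromethanesulfonate | COc1cc(OS(=O)(=O)C(F)(F)F)c([Si](C)(C)C)c(OC)c1OC
A10 | alternative 3 | 3,4,5-trimethoxybenzyne (1,2-didehydro-3,4,5-trimethoxybenzene) | COC1=CC#CC(OC)=C1OC
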